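Charge a small 1.50 equiv of partner and decide before running whether that reaches far enough by 50 min.

| flask | substrate | partner | remark | time |
|---|---|---|---|---|
| south | 20 mM | 2.1 equiv | run made earlier |  |
| south-west | 20 mM | 3.3 equiv | run made earlier |  |
| flask | 20 mM | 1.50 equiv |  | 50 min |

- south (time / min: substrate / %, mono adduct / %): 3.00: 55.6, 25.0; 10.0: 25.6, 25.0; 20.0: 16.4, 16.8; 25.0: 13.9, 16.2; 40.0: 11.4, 11.1; 50.0: 12.5, 11.9
- south-west (time / min: substrate / %, mono adduct / %): 4.00: 31.8, 25.9; 6.00: 22.9, 21.8; 12.0: 10.3, 13.0; 20.0: 4.4, 7.7; 30.0: 3.1, 5.0; 50.0: 3.5, 2.8

(readings scatter by 1 percentage point)

- the earlier runs were read with a standard deviation of 1 percentage point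
- candidate steps: substrate + partner -> mono adduct + by-product; partner + mono adduct -> double product + by-product; partner + double product -> triple product + by-product; double product -> decomposed reagent; substrate <-> dormant form

- the substrate standing at 50 min, as a percentage of the substrate charged
- the mono adduct standing at 50 min, as a percentage of the substrate charged
- the double product standing at 50 min, as a percentage of the substrate charged
- the triple product standing at 50 min, as a percentage of the substrate charged

Every addition uses one partner, so keep a ledger in fractions of the substrate charged. In the south run, substrate reads 11.4% at 40.0 min and 12.5% at 50.0 min, so assume its 2.1 equiv used. Subtract the mono adduct and divide by the pool, meaning everything that is neither substrate nor mono adduct, dormant form included. That reads as the depth, partner used beyond the mono adduct per molecule of that pool, 2.62.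

South substrate and mono adduct end level within scatter, so set them equal in this flask; the ledger then gives each 26.4%. Go round once more. That answer leaves a pool of 47.2%, smaller than the south pool of 75.6%, so scale the depth's excess over two by that ratio. Depth becomes 2.39 and each of substrate and mono adduct 23.5%. My pool is then 53.0%; with no dormant form counted in it, that splits into triple product 20.5%, and double product with its decay 32.5%. Half the substrate charged standing in that pool will do, so run 1.50 equiv unchanged.

The forecast says substrate 25%, mono adduct 23%, double product 28%, triple product 21%, with “Partner should be essentially gone by 50 min”. Its double product stands by itself, where my figure includes decay.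

The flask gives substrate 21.1%, mono adduct 20.6%, double product 7.42%, triple product 27.6%.

    substrate + partner → mono adduct + by-product (k = 0.0780 M⁻¹ s⁻¹)
    partner + mono adduct → double product + by-product (k = 0.120 M⁻¹ s⁻¹)
    partner + double product → triple product + by-product (k = 0.160 M⁻¹ s⁻¹)
    double product → decomposed reagent (k = 4.60 × 10⁻⁴ s⁻¹)
    substrate ⇌ dormant form (K = 0.390, k = 4.50 × 10⁻⁴ s⁻¹)

In the flask, partner, the limiting reagent, stands at 1.8% of its charge, double product plus decomposed reagent make 21.9%, and dormant form, which my split left out, stands at 8.72%. The depth of this flask comes to 2.18, less than the 2.62 read in the south run; that south depth, applied to this flask's standings, asks 1.73 equiv. Now take the neighbouring flask with 0.900 equiv of partner: the south depth asks 1.31 equiv on its readings. Its own depth reads 1.58, less than this flask's, and its triple product stands at 10.3%.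

The runs stem from a simulated flask for substances that don't exist, and the scatter is random.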